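A charge of J, 0.089 M, meets a solution that starts with none of Z and can hold 25 mM of it, so the charge is 3.56 times one saturated load of Z. I assume that each Q costs one Z.

| setting | Monday's | Tuesday's | noon | spring | midnight | autumn |
|---|---|---|---|---|---|---|
| J | 0.044 M | 0.18 M | 0.089 M | 0.089 M | 0.089 M | 0.089 M |
| Z | 25 mM (held) | 25 mM (held) | 25 mM (held) | 25 mM (held) | 25 mM (held) | 25 mM (held) |
| temperature | 0 °C | 50 °C | 65 °C | 5 °C | 95 °C | 35 °C |
| remark | run made earlier | run made earlier |  |  |  |  |
| time |  |  | 20 min | 20 min | 20 min | 20 min |

| run | time / min | Q / % | J / % |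
|---|---|---|---|
| Monday's | 40.0 | 3.2 | 96.2 |
| Monday's | 60.0 | 4.0 | 94.6 |
| Monday's | 90.0 | 7.5 | 93.3 |
| Monday's | 150 | 10.8 | 86.7 |
| Monday's | 180 | 14.4 | 85.4 |
| Monday's | 300 | 23.9 | 77.3 |
| Monday's | 480 | 33.8 | 66.9 |
| Tuesday's | 6.00 | 5.6 | 94.4 |
| Tuesday's | 12.0 | 12.8 | 87.9 |
| Tuesday's | 15.0 | 14.9 | 85.2 |
| Tuesday's | 25.0 | 24.0 | 76.3 |
| Tuesday's | 30.0 | 27.6 | 72.9 |
| Tuesday's | 40.0 | 34.2 | 66.4 |

(each reading ± 1 percentage point)

1. which flask leads in amount of Q, in percent of the J charged ("all alike" within 1.5 percentage points) (noon / spring / midnight / autumn / all alike)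
2. how much Q is there at the end, in percent of the J charged: noon
3. how much Q is there at the end, in percent of the J charged: spring
4. how much Q is there at the end, in percent of the J charged: midnight
5. how much Q is there at the end, in percent of the J charged: autumn

- at the start none of Z is in solution

On that assumption, Tuesday's flask had taken 2.46 saturated loads of Z by its last reading, so Z must keep crossing into solution. Its first 15.0 min read as a draw of 1.79 mM/min. I fold this draw, the time and the charge into one number:

gas share = draw × time ÷ charge of J = 40.2 %

This is the gas share, the percent of the J charged that Tuesday's draw of Z can turn within the time. The four flasks have the same charge and time, so they have the same gas share. Below it, a reckoning from temperature needs no more Z than a run has shown. Above it, the crossing of Z may become the rate-limiting step, though the draw is a reading at one temperature and not a proven ceiling.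

The forecast puts midnight first, with 64 % there, 31 % at noon, 10 % in autumn and 2.3 % in spring, and warns: “Falling Z solubility, a dissolution lag, or reversibility could lower them”. Midnight's figure stands 1.59 times as high as the gas share, while noon's stands lower. My own reckoning differs from the forecast in one place: I hold midnight at 40.2 %, which still leaves it ahead of noon. One number is not enough here, since a value shared by the four flasks can trim a forecast but cannot rank flasks beneath it.

    J + D ⇌ Q + X (K = 4.10, k = 0.0270 /M/s, Ea = 74.0 kJ/mol, ΔH = 29.0 kJ/mol)
    D → G (k = 4.60 × 10⁻⁴ /s, Ea = 104 kJ/mol)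
    Z ⇌ D, rate k3*(csat - [D]) (kL = 0.00170 /s)
    (constants at 35 °C)

Noon leads with 28.2 %, then autumn with 22.0 %, midnight with 15.3 % and spring with 1.98 %. Midnight ends below the gas share, and at 20.0 min its dissolved D stands at 1.12 × 10⁻⁴ M, less than noon's 0.00150 M. Stretched to 80 min, the gas share reaches 161 %, yet spring then reads 11.1 % of Q, with D at 0.0236 M.

Readings and results were generated by integration on assumed constants; noise was put on by code.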